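## Retrosynthetic overview

1. Feature: O1 of the oxolane joins two benzylic carbons, C2 (ring B) and C5 (ring A). The 2,3-cis-3,4-trans-4,5-cis core is C2-symmetric and both rings carry the same (7R,8R) arm, so one arm-bearing aldehyde supplies both halves.
2. Last disconnections: the two arm hydroxyls come from TIPS ethers, and C3–CH3 comes from C3–CO2Me.
3. Key disconnection C2–C3: C2 begins as the OCH2 of a 4-alkoxy-3-methoxybenzyl ether on the C5 oxygen, and C3 as the diazo carbon of a 2-diazo ester. Rhodium carbenoid 1,5 C–H insertion closes the oxolane, the only ring that is built.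
4. The diazo ester comes from the butanoate by deacylative diazo transfer. The butanoate comes by Arndt–Eistert homologation of the O-benzylated Evans syn aldol acid (sets C4 and C5). The benzyl donor is the trichloroacetimidate made from the same aldehyde.
5. Aldehyde: Mitsunobu inversion of ethyl (S)-lactate (C8), Weinreb ketone synthesis, Felkin–Anh reduction (C7), silylation, then bromine–lithium exchange and formylation.

Key step: step 15

Abbreviations: Ar* = 3-methoxy-4-{[(1R,2R)-1-(3,4-dimethoxyphenyl)-1-(triisopropylsilyloxy)propan-2-yl]oxy}phenyl. C7 and C8 are the carbinol carbon and the aryloxy-bearing carbon of an arm. Oxolane numbering (O1, C2–C5) is used for the core atoms from the aldol onward.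

Assumption: the target is taken exactly as drawn, with threo (7R,8R) arms on a (2R,3S,4S,5R) oxolane.

Remarks:
- 4-Bromo-2-methoxyphenol is used as the phenol, so no aldehyde protecting group is needed. The formyl group is introduced once the arm is complete.
- Metal alkoxide adducts that are only hydrolysed on work-up are not numbered.

## Route

Step 1
Reactants: 1 4-bromo-2-methoxyphenol; 2 ethyl (S)-lactate
Product: 3 ethyl (R)-2-(4-bromo-2-methoxyphenoxy)propanoate
Conditions: PPh3, DIAD, THF, 0 °C → rt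
Reagents that add atoms: none
Why: Mitsunobu etherification, in which the phenol displaces the activated lactate oxygen by SN2 with inversion, so that the (S) carbinol carbon becomes the (R)-configured C8 of the arm.

Step 2
Reactants: 3 ethyl (R)-2-(4-bromo-2-methoxyphenoxy)propanoate
Product: 4 (R)-2-(4-bromo-2-methoxyphenoxy)-N-methoxy-N-methylpropanamide
Conditions: MeNH(OMe)·HCl, i-PrMgCl, THF, −20 → 0 °C; H2O
Reagents that add atoms: N,O-dimethylhydroxylamine hydrochloride, CNOC.Cl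
Why: Weinreb amide synthesis by aminolysis of the ester with the chloromagnesium amide made in the flask, fast enough below 0 °C that the alpha-aryloxy stereocentre C8 is not enolised and the electron-rich aryl bromide does not exchange.

Step 3
Reactants: 4 (R)-2-(4-bromo-2-methoxyphenoxy)-N-methoxy-N-methylpropanamide; 5 4-bromoveratrole
Product: 7 (R)-2-(4-bromo-2-methoxyphenoxy)-1-(3,4-dimethoxyphenyl)propan-1-one, via arylmagnesium bromide 6 (not isolated)
Conditions: 5, Mg, THF, 40 °C; decanted onto 4, THF, 0 °C; H2O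
Reagents that add atoms: magnesium, [Mg] (kept in 6 only)
Why: Weinreb ketone synthesis with a Grignard reagent, which stops after one addition because the carbonyl group is set free only on hydrolysis, so that over-addition and base-induced epimerisation at C8 are both avoided.

Step 4
Reactants: 7 (R)-2-(4-bromo-2-methoxyphenoxy)-1-(3,4-dimethoxyphenyl)propan-1-one
Product: 8 (1R,2R)-2-(4-bromo-2-methoxyphenoxy)-1-(3,4-dimethoxyphenyl)propan-1-ol
Conditions: Bu4NBH4, CH2Cl2–MeOH, −78 → −20 °C; H2O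
Reagents that add atoms: none
Why: Felkin–Anh controlled borohydride reduction: with the non-coordinating Bu4N+ counter-ion no chelate can form, the polar C8–OAr bond stands perpendicular to the carbonyl group and hydride enters anti to it past the C8 hydrogen, which should set C7 as R (threo arm), any erythro isomer being removed by chromatography.

Step 5
Reactants: 8 (1R,2R)-2-(4-bromo-2-methoxyphenoxy)-1-(3,4-dimethoxyphenyl)propan-1-ol
Product: 9 Ar*–Br, [(1R,2R)-2-(4-bromo-2-methoxyphenoxy)-1-(3,4-dimethoxyphenyl)propoxy]triisopropylsilane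
Conditions: TIPSOTf, 2,6-lutidine, CH2Cl2, 0 °C → rt
Reagents that add atoms: triisopropylsilyl triflate, CC(C)[Si](OS(=O)(=O)C(F)(F)F)(C(C)C)C(C)C
Why: Silyl ether formation with a silyl triflate and a hindered pyridine base, which is reactive enough for this crowded benzylic alcohol, keeps the medium non-acidic so that C7 is not ionised, and installs a group bulky enough to shield the C7–H bond from the later carbenoid.

Step 6
Reactants: 9 Ar*–Br
Product: 11 Ar*–CHO (3-methoxy-4-arm-substituted benzaldehyde), via aryllithium 10 (not isolated)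
Conditions: n-BuLi, THF, −78 °C; DMF, −78 → 0 °C; H2O
Reagents that add atoms: N,N-dimethylformamide, CN(C)C=O; n-butyllithium, [Li]CCCC (lithium kept in 10 only)
Why: Bromine–lithium exchange followed by formylation with DMF (Bouveault aldehyde synthesis), the exchange at −78 °C being much faster than any deprotonation and the silyl and aryl ethers being inert to it.

Step 7
Reactants: 11 Ar*–CHO
Product: 12 Ar*–CH2OH
Conditions: NaBH4, THF–MeOH, 0 °C
Reagents that add atoms: none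
Why: Chemoselective borohydride reduction of the aromatic aldehyde, the only reducible group present.

Step 8
Reactants: 12 Ar*–CH2OH
Product: 13 Ar*–CH2 2,2,2-trichloroacetimidate
Conditions: Cl3CCN, DBU (10 mol %), CH2Cl2, 0 °C
Reagents that add atoms: trichloroacetonitrile, N#CC(Cl)(Cl)Cl
Why: Base-catalysed addition of the benzylic alcohol to trichloroacetonitrile (trichloroacetimidate synthesis), a process that leaves the silyl ether alone and gives a donor that is used promptly because 3,4-dialkoxybenzyl imidates ionise easily.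

Step 9
Reactants: 14 (R)-4-benzyl-3-propionyloxazolidin-2-one; 11 Ar*–CHO
Product: 16 (R)-4-benzyl-3-[(2R,3R)-3-Ar*-3-hydroxy-2-methylpropanoyl]oxazolidin-2-one, via boron enolate 15 (not isolated)
Conditions: 14, Bu2BOTf, Et3N, CH2Cl2, −78 → 0 °C; 11, −78 → 0 °C; pH 7 buffer, MeOH, 30% H2O2, 0 °C
Reagents that add atoms: dibutylboron triflate, CCCCB(CCCC)OS(=O)(=O)C(F)(F)F (boron kept in 15 only)
Why: Evans syn aldol reaction: the (Z)-boron enolate 15 reacts through a closed Zimmerman–Traxler chair on the enolate face left open by the benzyl group of the (R)-auxiliary, which should give the (2R,3R) syn adduct and thereby set C4 (S in the target) and C5 (R) of the oxolane in their cis relation.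

Step 10
Reactants: 16 aldol adduct; 13 Ar*–CH2 trichloroacetimidate
Product: 17 (R)-4-benzyl-3-[(2R,3R)-3-Ar*-3-(Ar*-methoxy)-2-methylpropanoyl]oxazolidin-2-one
Conditions: La(OTf)3 (5 mol %), toluene, 0 °C → rt
Reagents that add atoms: none
Why: Lewis-acid-catalysed O-alkylation with a trichloroacetimidate, in which the 3,4-dialkoxybenzyl donor ionises under a very mild catalyst and is captured by the free hydroxyl, so that no base is present to trigger retro-aldol cleavage and the C5–O bond is never broken.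

Step 11
Reactants: 17 O-benzylated imide
Product: 19 (2R,3R)-3-Ar*-3-(Ar*-methoxy)-2-methylpropanoic acid, via peroxy acid 18 (not isolated)
Conditions: LiOH, 30% H2O2, THF–H2O, 0 °C; aq Na2SO3; dilute HCl to pH 4, 0 °C
Reagents that add atoms: hydrogen peroxide, OO
Why: Hydroperoxide cleavage of the N-acyloxazolidinone, in which the small alpha-effect nucleophile attacks the exocyclic carbonyl group even of a hindered imide, sulfite then reduces peroxy acid 18, and the etherified C5 oxygen rules out retro-aldol loss.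

Step 12
Reactants: 19 acid
Product: 21 (3R,4R)-4-Ar*-4-(Ar*-methoxy)-1-diazo-3-methylbutan-2-one, via mixed anhydride 20 (not isolated)
Conditions: i-BuOCOCl, N-methylmorpholine, THF, −20 °C; CH2N2, Et2O, −20 → 0 °C
Reagents that add atoms: diazomethane, C=[N+]=[N-]; isobutyl chloroformate, CC(C)COC(=O)Cl (kept in 20 only)
Why: First stage of the Arndt–Eistert homologation, C-acylation of diazomethane by the mixed carbonic anhydride 20, which is formed cold with a weak amine base so that the alpha stereocentre (future C4) is not epimerised.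

Step 13
Reactants: 21 diazoketone
Product: 23 methyl (3S,4R)-4-Ar*-4-(Ar*-methoxy)-3-methylbutanoate, via ketene 22 (not isolated)
Conditions: AgO2CPh (10 mol %), Et3N, THF–MeOH, −25 °C → rt, dark
Reagents that add atoms: methanol, CO
Why: Wolff rearrangement (second stage of the Arndt–Eistert homologation): silver-induced loss of N2 with 1,2-shift of the stereogenic carbon, which migrates with retention, gives ketene 22 and methanol adds to it to give the ester.

Step 14
Reactants: 23 methyl butanoate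
Product: 26 methyl (3S,4R)-4-Ar*-4-(Ar*-methoxy)-2-diazo-3-methylbutanoate, via lithium enolate 24 (not isolated), via trifluoroacetyl ester 25 (not isolated)
Conditions: LiN(SiMe3)2, THF, −78 °C; CF3CO2CH2CF3, −78 °C; aq NH4Cl; then 4-AcNHC6H4SO2N3, Et3N, H2O (1 equiv), MeCN, rt
Reagents that add atoms: 4-acetamidobenzenesulfonyl azide, CC(=O)Nc1ccc(cc1)S(=O)(=O)N=[N+]=[N-]; 2,2,2-trifluoroethyl trifluoroacetate, FC(F)(F)COC(=O)C(F)(F)F (kept in 25 only); lithium hexamethyldisilazide, [Li]N([Si](C)(C)C)[Si](C)(C)C (lithium kept in 24 only)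
Why: Deacylative Regitz diazo transfer: Claisen-type C-trifluoroacetylation of enolate 24 makes C2 of the butanoate acidic enough for amine-promoted transfer from the sulfonyl azide, the trifluoroacetyl group leaves on the sulfonamide nitrogen, and beta-elimination is not possible because the ether oxygen is gamma to the ester.

Step 15
Reactants: 26 methyl (3S,4R)-4-Ar*-4-(Ar*-methoxy)-2-diazo-3-methylbutanoate
Product: 28 methyl (2R,3S,4S,5R)-2,5-bis(Ar*)-4-methyloxolane-3-carboxylate, via rhodium carbenoid 27 (not isolated)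
Conditions: Rh2(O2CCPh3)4 (2 mol %), 4 Å MS, CH2Cl2, −78 → −20 °C, slow addition of 26
Reagents that add atoms: none
Why: Rh2(O2CCPh3)4 takes N2 out of 26 and leaves the electrophilic carbenoid 27 at C3, whose empty orbital draws hydride character from one O1–CH2 hydrogen while C2–C3 forms in the same asynchronous three-centre event, with retention at C2. The closest known reaction type is the dirhodium-carboxylate-catalysed intramolecular 1,5 C–H insertion of 2-alkyl-2-diazo esters alpha to an ether oxygen, which gives oxolane-3-carboxylates. The oxolane, the only ring closed, forms by 1,5-insertion through a six-centre array made of C3, C4, C5, O1, C2 and the migrating hydrogen. For C2 relative to C3, bulky dirhodium carboxylates at low temperature are known to place aryl and ester cis in benzylic insertions (2-arylcyclopentanecarboxylates from 2-diazo-6-arylhexanoates, 2-aryl-2,3-dihydrobenzofuran-3-carboxylates), because the aryl group on the reacting carbon turns away from the ligand wall. Of the two 2,3-cis arrays the one on the face that already holds the C4 methyl and ring A would be an all-cis ring, so the C4 and C5 stereocentres should pick the opposite carbene face (C3 = S) and the matching diastereotopic hydrogen (C2 = R), which is the cis-trans-cis array. The step needs chemoselectivity over 1,2-hydride migration from C4–H, over attack on the ortho carbons of ring A and over the arm carbinol C–H bonds; the first is held back by the triphenylacetate ligands at −78 °C, and the others by the fact that the target C–H is the only one within five-ring reach that is activated both by O1 and by the para-alkoxy group of ring B, the arm C–H bonds being remote and shielded by TIPS.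

Step 16
Reactants: 28 oxolane ester
Product: 29 [(2R,3R,4S,5R)-2,5-bis(Ar*)-4-methyloxolan-3-yl]methanol
Conditions: LiAlH4, THF, −20 → 0 °C; H2O
Reagents that add atoms: none
Why: Ester reduction with LiAlH4, run cold so that hydride addition outruns enolisation of the kinetically set, epimerisable C3 centre, while silyl, benzylic and aryl ethers are inert.

Step 17
Reactants: 29 primary alcohol
Product: 30 [(2R,3R,4S,5R)-2,5-bis(Ar*)-4-methyloxolan-3-yl]methyl methanesulfonate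
Conditions: MsCl, Et3N, CH2Cl2, 0 °C
Reagents that add atoms: methanesulfonyl chloride, CS(=O)(=O)Cl
Why: Mesylation of the primary alcohol under standard amine-base conditions, which touches no stereocentre.

Step 18
Reactants: 30 mesylate
Product: 31 (2R,3S,4S,5R)-2,5-bis(Ar*)-3,4-dimethyloxolane
Conditions: LiBHEt3, THF, 0 → 40 °C
Reagents that add atoms: none
Why: SN2 hydride displacement of the primary mesylate by the strongly nucleophilic triethylborohydride, the standard way to turn an oxolane CH2OH group into CH3, with no change at C3.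

Step 19
Reactants: 31 bis-TIPS ether
Product: 32 CNP0116650.3, (1R,1'R,2R,2'R)-2,2'-{[(2R,3S,4S,5R)-3,4-dimethyloxolane-2,5-diyl]bis[(2-methoxy-4,1-phenylene)oxy]}bis[1-(3,4-dimethoxyphenyl)propan-1-ol]
Conditions: Bu4NF, THF, 0 °C → rt; H2O
Reagents that add atoms: none
Why: Fluoride-induced cleavage of both silyl ethers, driven by the Si–F bond and neutral enough to leave the benzylic C–O bonds and all eight stereocentres intact.

## Compound list

1 | 4-bromo-2-methoxyphenol | COc1cc(Br)ccc1O | starting material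
2 | ethyl (S)-lactate | C[C@H](O)C(=O)OCC | starting material
3 | ethyl (R)-2-(4-bromo-2-methoxyphenoxy)propanoate | CCOC(=O)[C@@H](C)Oc1ccc(Br)cc1OC | intermediate
4 | (R)-2-(4-bromo-2-methoxyphenoxy)-N-methoxy-N-methylpropanamide | CON(C)C(=O)[C@@H](C)Oc1ccc(Br)cc1OC | intermediate
5 | 4-bromoveratrole | COc1ccc(Br)cc1OC | starting material
6 | 3,4-dimethoxyphenylmagnesium bromide (not isolated) | COc1ccc([Mg]Br)cc1OC | intermediate
7 | (R)-2-(4-bromo-2-methoxyphenoxy)-1-(3,4-dimethoxyphenyl)propan-1-one | COc1ccc(C(=O)[C@@H](C)Oc2ccc(Br)cc2OC)cc1OC | intermediate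
8 | (1R,2R)-2-(4-bromo-2-methoxyphenoxy)-1-(3,4-dimethoxyphenyl)propan-1-ol | COc1ccc([C@@H](O)[C@@H](C)Oc2ccc(Br)cc2OC)cc1OC | intermediate
9 | Ar*–Br | COc1ccc([C@@H](O[Si](C(C)C)(C(C)C)C(C)C)[C@@H](C)Oc2ccc(Br)cc2OC)cc1OC | intermediate
10 | Ar*–Li (not isolated) | COc1ccc([C@@H](O[Si](C(C)C)(C(C)C)C(C)C)[C@@H](C)Oc2ccc([Li])cc2OC)cc1OC | intermediate
11 | Ar*–CHO | COc1ccc([C@@H](O[Si](C(C)C)(C(C)C)C(C)C)[C@@H](C)Oc2ccc(C=O)cc2OC)cc1OC | intermediate
12 | Ar*–CH2OH | COc1ccc([C@@H](O[Si](C(C)C)(C(C)C)C(C)C)[C@@H](C)Oc2ccc(CO)cc2OC)cc1OC | intermediate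
13 | Ar*–CH2 2,2,2-trichloroacetimidate | COc1ccc([C@@H](O[Si](C(C)C)(C(C)C)C(C)C)[C@@H](C)Oc2ccc(COC(=N)C(Cl)(Cl)Cl)cc2OC)cc1OC | intermediate
14 | (R)-4-benzyl-3-propionyloxazolidin-2-one | CCC(=O)N1[C@H](Cc2ccccc2)COC1=O | starting material
15 | (Z)-dibutylboron enolate of 14 (not isolated) | C/C=C(\OB(CCCC)CCCC)N1[C@H](Cc2ccccc2)COC1=O | intermediate
16 | (R)-4-benzyl-3-[(2R,3R)-3-Ar*-3-hydroxy-2-methylpropanoyl]oxazolidin-2-one | O[C@@H](c1ccc(O[C@H](C)[C@H](O[Si](C(C)C)(C(C)C)C(C)C)c2ccc(OC)c(OC)c2)c(OC)c1)[C@@H](C)C(=O)N3[C@H](Cc4ccccc4)COC3=O | intermediate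
17 | (R)-4-benzyl-3-[(2R,3R)-3-Ar*-3-(Ar*-methoxy)-2-methylpropanoyl]oxazolidin-2-one | COc1ccc([C@@H](O[Si](C(C)C)(C(C)C)C(C)C)[C@@H](C)Oc2ccc(CO[C@@H](c3ccc(O[C@H](C)[C@H](O[Si](C(C)C)(C(C)C)C(C)C)c4ccc(OC)c(OC)c4)c(OC)c3)[C@@H](C)C(=O)N5[C@H](Cc6ccccc6)COC5=O)cc2OC)cc1OC | intermediate
18 | (2R,3R)-3-Ar*-3-(Ar*-methoxy)-2-methylpropaneperoxoic acid (not isolated) | COc1ccc([C@@H](O[Si](C(C)C)(C(C)C)C(C)C)[C@@H](C)Oc2ccc(CO[C@@H](c3ccc(O[C@H](C)[C@H](O[Si](C(C)C)(C(C)C)C(C)C)c4ccc(OC)c(OC)c4)c(OC)c3)[C@@H](C)C(=O)OO)cc2OC)cc1OC | intermediate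
19 | (2R,3R)-3-Ar*-3-(Ar*-methoxy)-2-methylpropanoic acid | COc1ccc([C@@H](O[Si](C(C)C)(C(C)C)C(C)C)[C@@H](C)Oc2ccc(CO[C@@H](c3ccc(O[C@H](C)[C@H](O[Si](C(C)C)(C(C)C)C(C)C)c4ccc(OC)c(OC)c4)c(OC)c3)[C@@H](C)C(=O)O)cc2OC)cc1OC | intermediate
20 | isobutyl carbonic anhydride of 19 (not isolated) | COc1ccc([C@@H](O[Si](C(C)C)(C(C)C)C(C)C)[C@@H](C)Oc2ccc(CO[C@@H](c3ccc(O[C@H](C)[C@H](O[Si](C(C)C)(C(C)C)C(C)C)c4ccc(OC)c(OC)c4)c(OC)c3)[C@@H](C)C(=O)OC(=O)OCC(C)C)cc2OC)cc1OC | intermediate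
21 | (3R,4R)-4-Ar*-4-(Ar*-methoxy)-1-diazo-3-methylbutan-2-one | COc1ccc([C@@H](O[Si](C(C)C)(C(C)C)C(C)C)[C@@H](C)Oc2ccc(CO[C@@H](c3ccc(O[C@H](C)[C@H](O[Si](C(C)C)(C(C)C)C(C)C)c4ccc(OC)c(OC)c4)c(OC)c3)[C@@H](C)C(=O)C=[N+]=[N-])cc2OC)cc1OC | intermediate
22 | (3S,4R)-4-Ar*-4-(Ar*-methoxy)-3-methylbut-1-en-1-one, the ketene (not isolated) | COc1ccc([C@@H](O[Si](C(C)C)(C(C)C)C(C)C)[C@@H](C)Oc2ccc(CO[C@@H](c3ccc(O[C@H](C)[C@H](O[Si](C(C)C)(C(C)C)C(C)C)c4ccc(OC)c(OC)c4)c(OC)c3)[C@@H](C)C=C=O)cc2OC)cc1OC | intermediate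
23 | methyl (3S,4R)-4-Ar*-4-(Ar*-methoxy)-3-methylbutanoate | COc1ccc([C@@H](O[Si](C(C)C)(C(C)C)C(C)C)[C@@H](C)Oc2ccc(CO[C@@H](c3ccc(O[C@H](C)[C@H](O[Si](C(C)C)(C(C)C)C(C)C)c4ccc(OC)c(OC)c4)c(OC)c3)[C@@H](C)CC(=O)OC)cc2OC)cc1OC | intermediate
24 | lithium enolate of 23 (not isolated, enolate geometry open) | COc1ccc([C@@H](O[Si](C(C)C)(C(C)C)C(C)C)[C@@H](C)Oc2ccc(CO[C@@H](c3ccc(O[C@H](C)[C@H](O[Si](C(C)C)(C(C)C)C(C)C)c4ccc(OC)c(OC)c4)c(OC)c3)[C@@H](C)C=C(O[Li])OC)cc2OC)cc1OC | intermediate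
25 | methyl (3S,4R)-4-Ar*-4-(Ar*-methoxy)-3-methyl-2-(trifluoroacetyl)butanoate (not isolated, C2 epimers and enol) | COc1ccc([C@@H](O[Si](C(C)C)(C(C)C)C(C)C)[C@@H](C)Oc2ccc(CO[C@@H](c3ccc(O[C@H](C)[C@H](O[Si](C(C)C)(C(C)C)C(C)C)c4ccc(OC)c(OC)c4)c(OC)c3)[C@@H](C)C(C(=O)C(F)(F)F)C(=O)OC)cc2OC)cc1OC | intermediate
26 | methyl (3S,4R)-4-Ar*-4-(Ar*-methoxy)-2-diazo-3-methylbutanoate (key-step precursor) | COc1ccc([C@@H](O[Si](C(C)C)(C(C)C)C(C)C)[C@@H](C)Oc2ccc(CO[C@@H](c3ccc(O[C@H](C)[C@H](O[Si](C(C)C)(C(C)C)C(C)C)c4ccc(OC)c(OC)c4)c(OC)c3)[C@@H](C)C(=[N+]=[N-])C(=O)OC)cc2OC)cc1OC | intermediate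
27 | carbenoid of 26 on Rh2(O2CCPh3)4, carbene carbon = C3 (not isolated; bridging carboxylates drawn monodentate) | COc1ccc([C@@H](O[Si](C(C)C)(C(C)C)C(C)C)[C@@H](C)Oc2ccc(CO[C@@H](c3ccc(O[C@H](C)[C@H](O[Si](C(C)C)(C(C)C)C(C)C)c4ccc(OC)c(OC)c4)c(OC)c3)[C@@H](C)C(=[Rh](OC(=O)C(c5ccccc5)(c5ccccc5)c5ccccc5)(OC(=O)C(c5ccccc5)(c5ccccc5)c5ccccc5)[Rh](OC(=O)C(c5ccccc5)(c5ccccc5)c5ccccc5)OC(=O)C(c5ccccc5)(c5ccccc5)c5ccccc5)C(=O)OC)cc2OC)cc1OC | intermediate
28 | methyl (2R,3S,4S,5R)-2,5-bis(Ar*)-4-methyloxolane-3-carboxylate (key-step product) | COc1ccc([C@@H](O[Si](C(C)C)(C(C)C)C(C)C)[C@@H](C)Oc2ccc([C@@H]3O[C@@H](c4ccc(O[C@H](C)[C@H](O[Si](C(C)C)(C(C)C)C(C)C)c5ccc(OC)c(OC)c5)c(OC)c4)[C@@H](C)[C@@H]3C(=O)OC)cc2OC)cc1OC | intermediate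
29 | [(2R,3R,4S,5R)-2,5-bis(Ar*)-4-methyloxolan-3-yl]methanol | COc1ccc([C@@H](O[Si](C(C)C)(C(C)C)C(C)C)[C@@H](C)Oc2ccc([C@@H]3O[C@@H](c4ccc(O[C@H](C)[C@H](O[Si](C(C)C)(C(C)C)C(C)C)c5ccc(OC)c(OC)c5)c(OC)c4)[C@@H](C)[C@@H]3CO)cc2OC)cc1OC | intermediate
30 | [(2R,3R,4S,5R)-2,5-bis(Ar*)-4-methyloxolan-3-yl]methyl methanesulfonate | COc1ccc([C@@H](O[Si](C(C)C)(C(C)C)C(C)C)[C@@H](C)Oc2ccc([C@@H]3O[C@@H](c4ccc(O[C@H](C)[C@H](O[Si](C(C)C)(C(C)C)C(C)C)c5ccc(OC)c(OC)c5)c(OC)c4)[C@@H](C)[C@@H]3COS(C)(=O)=O)cc2OC)cc1OC | intermediate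
31 | (2R,3S,4S,5R)-2,5-bis(Ar*)-3,4-dimethyloxolane | COc1ccc([C@@H](O[Si](C(C)C)(C(C)C)C(C)C)[C@@H](C)Oc2ccc([C@@H]3O[C@@H](c4ccc(O[C@H](C)[C@H](O[Si](C(C)C)(C(C)C)C(C)C)c5ccc(OC)c(OC)c5)c(OC)c4)[C@@H](C)[C@@H]3C)cc2OC)cc1OC | intermediate
32 | CNP0116650.3 | COc1ccc([C@@H](O)[C@@H](C)Oc2ccc([C@@H]3O[C@@H](c4ccc(O[C@H](C)[C@H](O)c5ccc(OC)c(OC)c5)c(OC)c4)[C@@H](C)[C@@H]3C)cc2OC)cc1OC | target

## Step count and risks

Total step count: 19. Longest linear sequence: 18 (steps 1–8 and 10–19; step 9 runs in parallel from 11).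

**Step 15.**
- What may go wrong, diversion of the carbenoid:
  - 1,2-hydride migration from C4
  - electrophilic attack on ring A
  - complete hydride transfer to a free oxocarbenium–enolate pair that recloses with little control
- What may go wrong, stereocontrol: erosion of the kinetic 2,3-cis preference.
- Fallback: it sets out from 11 and 10, returns at 31, and makes the C2–ring B bond instead of C2–C3.

Aldehyde 11 is crotylated with the (Z)-crotyldiisopinocampheylborane derived from (−)-alpha-pinene (Brown crotylation, then NaOH/H2O2) to give (1R,2S)-1-Ar*-2-methylbut-3-en-1-ol F1. Hydroboration with 9-BBN and oxidation gives (1R,2S)-1-Ar*-2-methylbutane-1,4-diol F2. TEMPO/PhI(OAc)2 closes this to (4S,5R)-5-Ar*-4-methyloxolan-2-one F3. LiN(SiMe3)2 and MeI methylate the enolate anti to the C4 methyl to give (3S,4S,5R)-5-Ar*-3,4-dimethyloxolan-2-one F4. i-Bu2AlH at −78 °C gives (3S,4S,5R)-5-Ar*-3,4-dimethyloxolan-2-ol F5, and PhSO2H with CaCl2 gives (3S,4S,5R)-5-Ar*-3,4-dimethyl-2-(phenylsulfonyl)oxolane F6. Aryllithium 10 is transmetallated with ZnBr2 to Ar*-zinc bromide F7. This adds to the oxocarbenium ion released from F6, a known entry to the 2,3-cis-3,4-trans-4,5-cis array of 2,5-diaryl-3,4-dimethyloxolanes, and gives 31.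

**Step 10.**
- What may go wrong:
  - acid-induced ionisation at the electron-rich C5 benzylic position, with epimerisation
  - Friedel–Crafts capture of the benzylic cation by the veratryl rings
  - rearrangement of the imidate before the hindered hydroxyl intercepts it
- Fallback: it sets out from 16 and 11, returns at 19, and makes the ether by acetal opening instead of cationic alkylation.

LiBH4 (THF, 1 equiv MeOH, 0 °C) reduces 16 to (1R,2S)-1-Ar*-2-methylpropane-1,3-diol F8. Condensation with aldehyde 11 (PPTS, toluene, azeotropic removal of water) gives (2R,4R,5S)-2,4-bis(Ar*)-5-methyl-1,3-dioxane F9. i-Bu2AlH coordinates to the less hindered CH2–O oxygen and cleaves that acetal C–O bond, giving (2S,3R)-3-Ar*-3-(Ar*-methoxy)-2-methylpropan-1-ol F10. TEMPO/PhI(OAc)2 in MeCN–H2O oxidises F10 to acid 19.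

**Step 14.**
- What may go wrong: incomplete or O-selective acylation of the hindered ester enolate, so that the diazo transfer stalls at unactivated ester.
- Fallback: it sets out from 23, returns at 26, and brings in nitrogen as azide.

The potassium enolate (KN(SiMe3)2, THF, −78 °C) is azidated with 2,4,6-triisopropylbenzenesulfonyl azide and quenched with AcOH to give methyl (3S,4R)-4-Ar*-4-(Ar*-methoxy)-2-azido-3-methylbutanoate F11, whose C2 epimers converge later. Staudinger reduction (PMe3, THF–H2O) gives methyl (3S,4R)-2-amino-4-Ar*-4-(Ar*-methoxy)-3-methylbutanoate F12. Diazotisation with isoamyl nitrite and catalytic AcOH in warm CHCl3 gives 26.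

## Further compounds

F1 | step 15 | (1R,2S)-1-Ar*-2-methylbut-3-en-1-ol | O[C@@H](c1ccc(O[C@H](C)[C@H](O[Si](C(C)C)(C(C)C)C(C)C)c2ccc(OC)c(OC)c2)c(OC)c1)[C@@H](C)C=C
F2 | step 15 | (1R,2S)-1-Ar*-2-methylbutane-1,4-diol | O[C@@H](c1ccc(O[C@H](C)[C@H](O[Si](C(C)C)(C(C)C)C(C)C)c2ccc(OC)c(OC)c2)c(OC)c1)[C@@H](C)CCO
F3 | step 15 | (4S,5R)-5-Ar*-4-methyloxolan-2-one | O1[C@@H](c2ccc(O[C@H](C)[C@H](O[Si](C(C)C)(C(C)C)C(C)C)c3ccc(OC)c(OC)c3)c(OC)c2)[C@@H](C)CC1=O
F4 | step 15 | (3S,4S,5R)-5-Ar*-3,4-dimethyloxolan-2-one | O1[C@@H](c2ccc(O[C@H](C)[C@H](O[Si](C(C)C)(C(C)C)C(C)C)c3ccc(OC)c(OC)c3)c(OC)c2)[C@@H](C)[C@H](C)C1=O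
F5 | step 15 | (3S,4S,5R)-5-Ar*-3,4-dimethyloxolan-2-ol (anomers) | O1[C@@H](c2ccc(O[C@H](C)[C@H](O[Si](C(C)C)(C(C)C)C(C)C)c3ccc(OC)c(OC)c3)c(OC)c2)[C@@H](C)[C@H](C)C1O
F6 | step 15 | (3S,4S,5R)-5-Ar*-3,4-dimethyl-2-(phenylsulfonyl)oxolane (C2 epimers) | O1[C@@H](c2ccc(O[C@H](C)[C@H](O[Si](C(C)C)(C(C)C)C(C)C)c3ccc(OC)c(OC)c3)c(OC)c2)[C@@H](C)[C@H](C)C1S(=O)(=O)c4ccccc4
F7 | step 15 | Ar*-zinc bromide | COc1ccc([C@@H](O[Si](C(C)C)(C(C)C)C(C)C)[C@@H](C)Oc2ccc([Zn]Br)cc2OC)cc1OC
F8 | step 10 | (1R,2S)-1-Ar*-2-methylpropane-1,3-diol | O[C@@H](c1ccc(O[C@H](C)[C@H](O[Si](C(C)C)(C(C)C)C(C)C)c2ccc(OC)c(OC)c2)c(OC)c1)[C@@H](C)CO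
F9 | step 10 | (2R,4R,5S)-2,4-bis(Ar*)-5-methyl-1,3-dioxane | COc1ccc([C@@H](O[Si](C(C)C)(C(C)C)C(C)C)[C@@H](C)Oc2ccc([C@H]3O[C@@H](c4ccc(O[C@H](C)[C@H](O[Si](C(C)C)(C(C)C)C(C)C)c5ccc(OC)c(OC)c5)c(OC)c4)[C@@H](C)CO3)cc2OC)cc1OC
F10 | step 10 | (2S,3R)-3-Ar*-3-(Ar*-methoxy)-2-methylpropan-1-ol | COc1ccc([C@@H](O[Si](C(C)C)(C(C)C)C(C)C)[C@@H](C)Oc2ccc(CO[C@@H](c3ccc(O[C@H](C)[C@H](O[Si](C(C)C)(C(C)C)C(C)C)c4ccc(OC)c(OC)c4)c(OC)c3)[C@@H](C)CO)cc2OC)cc1OC
F11 | step 14 | methyl (3S,4R)-4-Ar*-4-(Ar*-methoxy)-2-azido-3-methylbutanoate (C2 epimers) | COc1ccc([C@@H](O[Si](C(C)C)(C(C)C)C(C)C)[C@@H](C)Oc2ccc(CO[C@@H](c3ccc(O[C@H](C)[C@H](O[Si](C(C)C)(C(C)C)C(C)C)c4ccc(OC)c(OC)c4)c(OC)c3)[C@@H](C)C(N=[N+]=[N-])C(=O)OC)cc2OC)cc1OC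
F12 | step 14 | methyl (3S,4R)-2-amino-4-Ar*-4-(Ar*-methoxy)-3-methylbutanoate (C2 epimers) | COc1ccc([C@@H](O[Si](C(C)C)(C(C)C)C(C)C)[C@@H](C)Oc2ccc(CO[C@@H](c3ccc(O[C@H](C)[C@H](O[Si](C(C)C)(C(C)C)C(C)C)c4ccc(OC)c(OC)c4)c(OC)c3)[C@@H](C)C(N)C(=O)OC)cc2OC)cc1OC
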